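## Structural features

The target is a eudesmane: a trans-fused decalin in which ring A (C1–C5, C10) and ring B (C5–C10) share the C5–C10 bond, with the angular methyl C14 on the quaternary C10 (β face) and the hydrogen on C5 on the α face. It has six stereocentres; C3, C4, C5, C6 and C7 form an unbroken chain and the sixth, C10, is bonded to C5. Ring A carries a trans-diaxial glycol (secondary 3α-hydroxyl, tertiary 4β-hydroxyl, equatorial 4α-methyl C15), which is the pattern left by diaxial opening of an epoxide. Ring B carries an axial 6β-benzoate and an equatorial 7β-isopropyl group, so the oxygens on C4 and C6 and the methyl C14 are all syn-axial on a crowded β face, and 6β is the less stable orientation at C6. The fragile points are the benzoate (hydrolysis, acyl shift to the neighbouring axial O4), the tertiary carbinol (elimination) and, along the way, any C4 ketone with a leaving group on C6 (β-elimination, retro-aldol). The real difficulty is the quaternary C10 in absolute and relative register with the C5 methine and the axial C6 oxygen. The key step uses the contiguous array C14–C10–C5–C6 next to a ring A carbonyl at C4: C10 is the β-carbon, C5 the α-carbon and C6 the carbinol carbon of a conjugate addition–aldol sequence, and the surviving C4 carbonyl is the handle for C15 and the 3,4-oxygenation.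

## Logic of the disconnections

**22 ⇒ 21.** The C4–O bond of the tertiary carbinol is cut (water as synthon), so both glycol oxygens trace to one oxirane. A 3α,4β-diaxial glycol is what diaxial opening of a 3α,4α-oxide gives, and the tertiary carbon is where an acid-activated oxirane opens. Two hydroxyls and two stereocentres collapse into one functional group. The forward step must bring oxygen to C4 from the crowded β face without losing or moving the ester.

**21 ⇒ 20.** Both C–O bonds of the oxirane are cut to the C3=C4 alkene. The alkene is trisubstituted and electron-rich, and its β face is closed by C14 and the 6β-ester. Two stereocentres are removed. The forward step needs α-face delivery of oxygen, which the substrate provides.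

**20 ⇒ 19.** The acyl–O6 bond is cut. The ester goes on before the glycol exists, because afterwards three hydroxyls would compete, and after all enolate chemistry, because an ester on C6 β to a C4 ketone would eliminate. The forward step is acylation of an axial, flanked alcohol.

**19 ⇒ 18 ⇒ 17.** The C6–H bond is cut (hydride synthon) and the resulting ketone 18 is traced to the epimeric carbinol 17. The key step is expected to place O6 equatorial (α), and passing through 18 erases this, so the route no longer depends on the C6 outcome of the aldol. The axial carbinol becomes a ketone reduction with a strong facial bias. The forward steps must make and reduce 18 without the C3=C4 bond moving into conjugation, and hydride must arrive from the α face.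

**17 ⇒ 15 (through 16).** The C4–C15 bond is cut to a methyl nucleophile and a C4 enol sulfonate, and the O–Si bond is put back. Cross-coupling fixes the methyl group and the alkene position in one operation, with no regiochemical choice as in a dehydration. The forward step needs a methyl donor that tolerates the silyl ether, and the ether must then come off under conditions that leave the alkene alone.

**15 ⇒ 13 (through 14).** The O–S bond is cut to the C4 ketone. The ketone is what the key step leaves behind, so no functional group has to be introduced. The forward step must enolise toward C3, not toward C5.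

**13 ⇒ 12.** The O–Si bond is cut. The free hydroxyl of 12 is aldol-related to the C4 ketone and would not survive a strong base. The forward step is a simple silylation, and a silyloxy group is a poor β-leaving group.

**12 ⇒ 11.** The C7–H and C8–H bonds are cut to the C7=C8 alkene. This removes the C7 stereocentre and exposes a metathesis retron. The forward step must add hydrogen to the α face, which is favoured by C14 and by the directing 6α-hydroxyl.

**11 ⇒ 10.** The C7=C8 bond is cut to two terminal alkenes. Ring B is opened to a cyclohexanone with two arms, which is an aldol retron. The forward step must close a six-membered ring onto a 1,1-disubstituted alkene.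

**10 ⇒ 4 + 8 + 7 (through 9).** The C10–C14 and C5–C6 bonds are cut. C10 is β and C5 is α to the C4 carbonyl and C6 is a carbinol, so one conjugate addition and one aldol account for both bonds and three stereocentres. This is the largest simplification of the route. The forward step must control the enone face, the face of the enolate at C5, and 1,2-addition to the enal. The skeletons of 4 and 7 are kept unchanged.

**4 ⇒ 1 + 2 (through 3).** The C9–C10 bond is cut to an allyl nucleophile and a vinylogous ester. The forward step is 1,2-addition followed by acid transposition, and it must not conjugate the skipped diene.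

**7 ⇒ 5 (through 6).** The C7=CH2 bond is cut to the saturated aldehyde and formaldehyde. The forward step is an amine-catalysed α-methylenation of an enolisable aldehyde.

## Other disconnections considered

**Alternative 1:** The cut is the C9–C10 bond of ring B, with ring A starting as an aromatic ring. In the forward step the potassium phenoxide of the iodo-phenol A2 (KOt-Bu) attacks the primary iodide at C9 through its para carbon C10, which closes ring B and de-aromatises ring A to the cross-conjugated dienone A1.
- **In favour:** the quaternary centre and ring B form in one event without a chiral catalyst. C15 and an oxygen on C3 are present from the start. The C6 oxygen is already β, so no inversion is needed. On these three points it is better than the chosen plan, which uses two steps for ring B and two for C6.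
- **Against:** C4, the other ring neighbour of C5, is ortho to the phenoxide oxygen and would close a six-membered ring equally well, so para must beat ortho C-alkylation. The C6–C7 stereo pair of A2 sits on a 2,6-disubstituted benzylic carbinol and must be built enantioselectively first. A1 has two alkenes too many in ring A, and C5 must later be reduced to the 5α-hydride. A 4β-hydroxyl trans to a 3α-hydroxyl cannot be reached from the C3 ketone directly, because enolate oxidation at C4 would come from the open α face. The ketone would therefore have to be converted into the same 3-ene that the chosen route reaches at 20.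
- **Comparison:** structurally it maps all fifteen carbons at once, but at the wrong oxidation level in ring A. Mechanistically it is a substrate-controlled intramolecular C-alkylation against a catalyst-controlled conjugate addition plus aldol; it avoids the C5/C10 facial problem of the chosen key step but pays for it with a later C5 reduction. In step economy it should be longer, because the chiral side chain and the ring A corrections each need roughly half a dozen steps.

**Alternative 2:** The cut is the pair C5–C10 and C1–C2, a Diels–Alder retron in ring A with the tether becoming ring B. In the forward step Me2AlCl activates the (E)-enal of triene A4, and its C10=C1 bond adds in the endo mode to the C5=C4–C3=C2 diene, closing both rings to the trans-fused aldehyde A3.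
- **In favour:** two rings and the C5–C10 fusion form in one concerted step. The 3-ene with C15 is in place where the chosen route needs it, so no enol triflate or methyl coupling is required. The 6β oxygen and 7β-isopropyl group come from an acyclic anti aldol without inversion. On the alkene and on C6 it is better than the chosen plan.
- **Against:** the dienophile must be β,β-disubstituted to make quaternary C10, and such enals react slowly. A strong Lewis acid is then needed next to an allylic silyl ether and an acid-sensitive diene. Trans fusion needs both the endo mode and the right diene face, and only allylic strain from C6 controls the face. The triene needs two geometrically defined trisubstituted alkenes. The formyl carbon on C1 is one carbon too many and must be excised by decarbonylation of a hindered secondary aldehyde, in practice with stoichiometric RhCl(PPh3)3.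
- **Comparison:** structurally it fits ring A very well but carries a superfluous carbon. Mechanistically one pericyclic event sets C5 and C10 together, which is an equal or better way to secure the fusion if the endo preference holds. In step economy it is short after the key step (decarbonylation, silyl-to-benzoyl exchange, epoxidation, hydrolysis) but long before it, so the totals should be similar.

**Alternative 3:** The cut is C6–C7 in ring B. In the forward step, under ZnBr2, the aldehyde A6 undergoes a carbonyl-ene reaction with the trisubstituted alkene of its side chain, as citronellal does. This closes ring B to the dienol A5 with an equatorial 6α-hydroxyl and an equatorial 7β-isopropenyl group.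
- **In favour:** no protecting groups and full atom economy. C6 and C7 are set together by a chair transition state. C15 and the 3-ene are already present, which is better than the chosen plan. Selective hydrogenation of the isopropenyl group of A5 would give compound 17 of the chosen route, so the endgame, including the inversion at C6, is identical and the two plans are equal there.
- **Against:** A6 is a β,γ-unsaturated aldehyde; its C5 can epimerise and its alkene can move into conjugation. It needs the same trans relationship between the C5 substituent and the C10 chain, so the facial problem of the chosen key step is moved, not removed. ZnBr2 can also divert the aldehyde into a Prins reaction with the ring alkene.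
- **Comparison:** structurally the cut is as central as the chosen one, and it leaves an isopropenyl group to reduce where metathesis leaves C7=C8 to reduce, which is equal. Mechanistically a concerted ene closure needing only a Lewis acid is simpler than a ruthenium carbene closure but less tolerant of the sensitive aldehyde. In step economy it is probably one or two steps shorter after ring closure, offset by the longer way to A6, where a ring ketone must become the methyl-bearing alkene next to a masked aldehyde.

Key step: step 3

Remark on the chemistry: a closed chair transition state of the ring-locked (E)-enolate should give the anti aldol (6α-hydroxyl after ring closure), so adduct 10 is drawn as the C6 epimer of what the target needs and C6 is corrected through the C6 ketone; eudesmane numbering is used throughout, with β meaning the face of the angular methyl C14.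

## Route

Step 1
Reactants: 1 3-ethoxycyclohex-2-en-1-one; 2 allylmagnesium bromide
Product: 4 3-allylcyclohex-2-en-1-one, via 1-allyl-3-ethoxycyclohex-2-en-1-ol 3 (not isolated)
Conditions: 2 (1.2 equiv), Et2O, 0 °C; then 1 M aq. HCl, 0 °C, 30 min
Reagents that add atoms: water O
Why: Stork–Danheiser transposition: the Grignard reagent adds 1,2 to the vinylogous ester, dilute acid ionises the tertiary allylic alcohol 3, water re-enters at the ethoxy-bearing carbon and ethanol is lost, which places the allyl group on the β-carbon of the new enone; brief cold acid keeps the skipped diene out of conjugation.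

Step 2
Reactants: 5 isovaleraldehyde
Product: 7 2-isopropylacrolein (3-methyl-2-methylidenebutanal), via 3-methyl-2-(pyrrolidin-1-ylmethyl)butanal 6 (not isolated)
Conditions: 37% aq. CH2O, pyrrolidine (10 mol%), EtCO2H (10 mol%), i-PrOH, 45 °C; distil
Reagents that add atoms: formaldehyde C=O
Why: Amine-catalysed Mannich condensation with formaldehyde followed by elimination of pyrrolidine from 6 (organocatalytic α-methylenation of an aldehyde); the enal is distilled and used fresh because α-substituted acroleins polymerise.

Step 3
Reactants: 4 3-allylcyclohex-2-en-1-one; 8 trimethylaluminium; 7 2-isopropylacrolein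
Product: 10 (2S,3R)-3-allyl-2-[(1R)-1-hydroxy-3-methyl-2-methylidenebutyl]-3-methylcyclohexan-1-one (anti aldol, side chain on C5 trans to the allyl arm), via dimethylaluminium enolate 9 (not isolated)
Conditions: Cu(OTf)2 (2 mol%), binaphthol-based N,N-bis(1-phenylethyl)phosphoramidite (4 mol%, enantiomer giving (R)-9), 8 (1.2 equiv), Et2O, −30 °C; then 7 (1.5 equiv), −78 → −30 °C; aq. potassium sodium tartrate
Reagents that add atoms: none
Why: Me3Al reduces Cu(OTf)2 to a monovalent copper–phosphoramidite complex that transfers methyl to the β-carbon C10 of 4 through a π-complex and a trivalent copper intermediate, and reductive elimination leaves the dimethylaluminium enolate 9 (C4=C5, O–Al), which is the known copper-catalysed asymmetric conjugate addition of trialkylaluminium reagents to 3-substituted cyclohexenones with aldol capture of the enolate. No ring is closed in this step. C10 is set by the chiral ligand, which selects the enone face; the ligand antipode is used if a test reaction shows the opposite sense. C5 is set by the substrate: the aldehyde adds axially to the half-chair enolate on the face opposite the pseudo-axial allyl arm of the new quaternary centre, so C6 ends trans to C9. C6 is set by the six-membered Al–O–C4=C5···C6=O chair with the isopropylvinyl group equatorial, so the ring-locked (E)-enolate gives the anti carbinol (6R, later 6α). The step needs 1,2- and not 1,4-addition to the enal and no methyl transfer from aluminium to the aldehyde; the α-branch of 7, the low temperature and the small excess of 8 secure this. The configuration at C6 is not critical because C6 passes through a ketone in steps 9 and 10.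

Step 4
Reactants: 10 (2S,3R)-3-allyl-2-[(1R)-1-hydroxy-3-methyl-2-methylidenebutyl]-3-methylcyclohexan-1-one
Product: 11 6α-hydroxy-15-noreudesm-7-en-4-one (trans-fused, 5α-H, 10β-methyl)
Conditions: second-generation Grubbs catalyst (5 mol%), CH2Cl2 (0.01 M), 40 °C
Reagents that add atoms: none
Why: Ring-closing metathesis: the ruthenium carbene loads on the monosubstituted allyl terminus and closes onto the 1,1-disubstituted alkene to give the six-membered ring with a trisubstituted C7=C8 bond, driven by loss of ethylene; the trans-diequatorial arms of 10 reach each other without strain and the free allylic hydroxyl is tolerated.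

Step 5
Reactants: 11 6α-hydroxy-15-noreudesm-7-en-4-one
Product: 12 6α-hydroxy-15-noreudesman-4-one (5α-H, 7α-H, 7β-isopropyl, 10β-methyl)
Conditions: [Ir(cod)(PCy3)(py)]PF6 (5 mol%), H2 (1 atm), CH2Cl2, 23 °C
Reagents that add atoms: none
Why: Hydroxyl-directed homogeneous hydrogenation: iridium binds the 6α-hydroxyl and delivers H2 to the α face of C7=C8, which is also the face free of the axial C14 methyl, so C7 receives an α-hydrogen and the isopropyl group ends β and equatorial.

Step 6
Reactants: 12 6α-hydroxy-15-noreudesman-4-one
Product: 13 6α-(triethylsilyloxy)-15-noreudesman-4-one
Conditions: Et3SiOTf, 2,6-lutidine, CH2Cl2, −78 → 0 °C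
Reagents that add atoms: triethylsilyl trifluoromethanesulfonate CC[Si](CC)(CC)OS(=O)(=O)C(F)(F)F
Why: Silylation of a secondary alcohol with a silyl triflate and a hindered pyridine base; the ether removes the aldol hydroxyl so the strong base of step 7 cannot trigger retro-aldol cleavage, and a silyloxy group is a far poorer β-leaving group than a benzoate.

Step 7
Reactants: 13 6α-(triethylsilyloxy)-15-noreudesman-4-one
Product: 15 6α-(triethylsilyloxy)-15-noreudesm-3-en-4-yl trifluoromethanesulfonate, via lithium enolate 14 (not isolated)
Conditions: LiN(i-Pr)2, THF, −78 °C; then N-(5-chloropyridin-2-yl)triflimide, −78 °C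
Reagents that add atoms: N-(5-chloropyridin-2-yl)bis(trifluoromethanesulfonyl)imide FC(F)(F)S(=O)(=O)N(c1ccc(Cl)cn1)S(=O)(=O)C(F)(F)F
Why: Kinetic deprotonation by the bulky amide at the unhindered C3 methylene and not at the C5 methine (flanked by quaternary C10 and C6), then O-sulfonylation of the enolate at low temperature; this fixes the future alkene at C3=C4.

Step 8
Reactants: 15 6α-(triethylsilyloxy)-15-noreudesm-3-en-4-yl trifluoromethanesulfonate
Product: 17 eudesm-3-en-6α-ol, via 6α-(triethylsilyloxy)eudesm-3-ene 16 (not isolated)
Conditions: MeZnCl (2 M in THF, 3 equiv), Pd(PPh3)4 (5 mol%), THF, 50 °C; then 2 M aq. HCl, MeOH, 23 °C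
Reagents that add atoms: methylzinc chloride C[Zn]Cl
Why: Negishi cross-coupling: oxidative addition of zerovalent palladium into the C4–OTf bond, transmetalation from zinc and reductive elimination form C4–C15 with the alkene fixed at C3=C4; the acidic methanol quench then cleaves the triethylsilyl ether of 16 without touching the trisubstituted alkene.

Step 9
Reactants: 17 eudesm-3-en-6α-ol
Product: 18 eudesm-3-en-6-one
Conditions: Dess–Martin periodinane, NaHCO3, CH2Cl2, 0 → 23 °C; used crude
Reagents that add atoms: none
Why: Dess–Martin oxidation of a secondary alcohol under bicarbonate buffer, neutral enough to keep the β,γ-unsaturated ketone out of conjugation and to leave C5 and C7 unchanged; 18 is taken on without chromatography.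

Step 10
Reactants: 18 eudesm-3-en-6-one
Product: 19 eudesm-3-en-6β-ol
Conditions: NaBH4, CeCl3·7H2O, MeOH, −40 °C
Reagents that add atoms: none
Why: Luche-type borohydride reduction: hydride attacks C6 from the α face because the β face is screened by the syn-axial C14 methyl, as in the reduction of 6-oxo-5α-steroids, and the axial 6β-alcohol also avoids the peri strain between an equatorial C6 oxygen and C15; the cerium salt keeps the medium near neutral so the alkene does not migrate.

Step 11
Reactants: 19 eudesm-3-en-6β-ol
Product: 20 eudesm-3-en-6β-yl benzoate
Conditions: BzCl, DMAP, pyridine, 0 → 40 °C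
Reagents that add atoms: benzoyl chloride O=C(Cl)c1ccccc1
Why: DMAP-catalysed acylation (acylpyridinium transfer) of the hindered axial alcohol; at this point the benzoate never faces a base-labile position β to a ketone and is in place before the glycol exists, so no hydroxyl has to be differentiated later.

Step 12
Reactants: 20 eudesm-3-en-6β-yl benzoate
Product: 21 3α,4α-epoxyeudesman-6β-yl benzoate
Conditions: mCPBA, NaHCO3, CH2Cl2, 0 °C
Reagents that add atoms: 3-chloroperoxybenzoic acid OOC(=O)c1cccc(Cl)c1
Why: Prilezhaev epoxidation of the electron-rich trisubstituted alkene; the β face is closed by the axial C14 methyl and the axial 6β-benzoate, so the peracid adds from the α face and sets C3 and C4 as the 3α,4α-oxide.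

Step 13
Reactants: 21 3α,4α-epoxyeudesman-6β-yl benzoate
Product: 22 3α,4β-dihydroxyeudesman-6β-yl benzoate (CNP0187831.1)
Conditions: 0.1 M aq. HClO4, THF, 0 → 23 °C
Reagents that add atoms: water O
Why: Acid-catalysed epoxide hydrolysis in the trans-diaxial (Fürst–Plattner) sense: the protonated oxirane opens at the tertiary C4 with inversion, and the oxygen enters from the β face either as water or through the carbonyl oxygen of the 6β-benzoate (a six-membered dioxanylium ion that water then hydrolyses, releasing the more hindered tertiary oxygen); both paths give the 3α,4β-diol with the 4α-methyl and the ester on O6.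

## Compound list

1 | 3-ethoxycyclohex-2-en-1-one | CCOC1=CC(=O)CCC1 | starting material
2 | allylmagnesium bromide | C=CC[Mg]Br | starting material
3 | 1-allyl-3-ethoxycyclohex-2-en-1-ol (racemic; bromomagnesium alkoxide until the acid quench) | C=CCC1(O)C=C(OCC)CCC1 | intermediate (not isolated)
4 | 3-allylcyclohex-2-en-1-one | C=CCC1=CC(=O)CCC1 | intermediate
5 | isovaleraldehyde (3-methylbutanal) | CC(C)CC=O | starting material
6 | 3-methyl-2-(pyrrolidin-1-ylmethyl)butanal | CC(C)C(CN1CCCC1)C=O | intermediate (not isolated)
7 | 2-isopropylacrolein (3-methyl-2-methylidenebutanal) | CC(C)C(=C)C=O | intermediate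
8 | trimethylaluminium | C[Al](C)C | starting material
9 | dimethylaluminium (R)-3-allyl-3-methylcyclohex-1-en-1-olate | C=CC[C@@]1(C)CCCC(O[Al](C)C)=C1 | intermediate (not isolated)
10 | (2S,3R)-3-allyl-2-[(1R)-1-hydroxy-3-methyl-2-methylidenebutyl]-3-methylcyclohexan-1-one | C=CC[C@@]1(C)CCCC(=O)[C@@H]1[C@@H](O)C(=C)C(C)C | intermediate
11 | 6α-hydroxy-15-noreudesm-7-en-4-one (5α-H, 10β-methyl) | CC(C)C1=CC[C@@]2(C)CCCC(=O)[C@@H]2[C@H]1O | intermediate
12 | 6α-hydroxy-15-noreudesman-4-one (5α-H, 7β-isopropyl, 10β-methyl) | CC(C)[C@@H]1CC[C@@]2(C)CCCC(=O)[C@@H]2[C@H]1O | intermediate
13 | 6α-(triethylsilyloxy)-15-noreudesman-4-one | CC(C)[C@@H]1CC[C@@]2(C)CCCC(=O)[C@@H]2[C@H]1O[Si](CC)(CC)CC | intermediate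
14 | lithium 6α-(triethylsilyloxy)-15-noreudesm-3-en-4-olate | [Li+].CC(C)[C@@H]1CC[C@@]2(C)CCC=C([O-])[C@@H]2[C@H]1O[Si](CC)(CC)CC | intermediate (not isolated)
15 | 6α-(triethylsilyloxy)-15-noreudesm-3-en-4-yl trifluoromethanesulfonate | CC(C)[C@@H]1CC[C@@]2(C)CCC=C(OS(=O)(=O)C(F)(F)F)[C@@H]2[C@H]1O[Si](CC)(CC)CC | intermediate
16 | 6α-(triethylsilyloxy)eudesm-3-ene | CC(C)[C@@H]1CC[C@@]2(C)CCC=C(C)[C@@H]2[C@H]1O[Si](CC)(CC)CC | intermediate (not isolated)
17 | eudesm-3-en-6α-ol | CC(C)[C@@H]1CC[C@@]2(C)CCC=C(C)[C@@H]2[C@H]1O | intermediate
18 | eudesm-3-en-6-one | CC(C)[C@@H]1CC[C@@]2(C)CCC=C(C)[C@@H]2C1=O | intermediate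
19 | eudesm-3-en-6β-ol | CC(C)[C@@H]1CC[C@@]2(C)CCC=C(C)[C@@H]2[C@@H]1O | intermediate
20 | eudesm-3-en-6β-yl benzoate | CC(C)[C@@H]1CC[C@@]2(C)CCC=C(C)[C@@H]2[C@@H]1OC(=O)c1ccccc1 | intermediate
21 | 3α,4α-epoxyeudesman-6β-yl benzoate | CC(C)[C@@H]1CC[C@@]2(C)CC[C@H]3O[C@@]3(C)[C@@H]2[C@@H]1OC(=O)c1ccccc1 | intermediate
22 | 3α,4β-dihydroxyeudesman-6β-yl benzoate (5α-H, 7β-isopropyl, 10β-methyl) | CC(C)[C@@H]1CC[C@@]2(C)CC[C@@H](O)[C@](C)(O)[C@@H]2[C@@H]1OC(=O)c1ccccc1 | target

## Step count and least certain steps

Total: 13 steps. Longest linear sequence: 12 steps (step 1, then steps 3–13).

**Step 3 (key step).** The most likely failure is poor facial discrimination at C5, because the new quaternary centre offers only methyl against allyl to steer the aldehyde. A sluggish aldol of the dimethylaluminium enolate would add to this by letting methyl transfer from residual Me3Al to the enal compete. Fallback: starting from 4, the same copper-catalysed methyl addition is run but the enolate is trapped with Me3SiOTf and isolated as (R)-trimethyl[(3-allyl-3-methylcyclohex-1-en-1-yl)oxy]silane F1. A separate Mukaiyama aldol of F1 with 7 (BF3·OEt2, CH2Cl2, −78 °C, open transition state, no aluminium alkyl present) comes back to the route at 10. C6 epimers from the open transition state are acceptable because C6 is oxidised in step 9; C5 epimers are removed by chromatography at 10 or 11.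

**Step 13.** The most likely failure is loss of the cationic character at C4 through elimination to allylic alcohols, or acyl transfer to O4 during benzoate-assisted opening, because the β approach to C4 lies between two axial groups. Fallback: starting from 19, hydroxyl-directed epoxidation (VO(acac)2, t-BuOOH, CH2Cl2) places the oxygen on the β face to give 3β,4β-epoxyeudesman-6β-ol F2. Benzoylation as in step 11 gives 3β,4β-epoxyeudesman-6β-yl benzoate F3. Dilute HClO4 then lets water enter at the unhindered secondary C3 from the open α face, again in the diaxial sense, and the sequence comes back to the route at 22.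

**Step 9 (with step 10).** The most likely failure is migration of the C3=C4 bond into conjugation with the new C6 ketone before or during the reduction, because the C5 hydrogen is both allylic and α to the carbonyl. Fallback: starting from 17, the alkene is epoxidised first (mCPBA, α face) to 3α,4α-epoxyeudesman-6α-ol F4. Oxidation gives 3α,4α-epoxyeudesman-6-one F5, which has no alkene left to migrate. Borohydride reduction from the α face gives 3α,4α-epoxyeudesman-6β-ol F6, and benzoylation comes back to the route at 21.

**Step 7.** The most likely failure is partial deprotonation at C5 followed by β-elimination of the silanolate, or equilibration of the enolate before it is trapped. Fallback: starting from 13, condensation with 2,4,6-triisopropylbenzenesulfonyl hydrazide gives the 2,4,6-triisopropylbenzenesulfonylhydrazone of 13 F7. A Shapiro reaction (n-BuLi, 2.2 equiv, THF, −78 → 0 °C; then MeI) deprotonates at C3, loses sulfinate and N2 to give the C4 vinyllithium, and methylation gives 16; the acidic methanol treatment of step 8 comes back to the route at 17.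

## Further compounds

F1 | step 3 | (R)-trimethyl[(3-allyl-3-methylcyclohex-1-en-1-yl)oxy]silane | C=CC[C@@]1(C)CCCC(O[Si](C)(C)C)=C1
F2 | step 13 | 3β,4β-epoxyeudesman-6β-ol | CC(C)[C@@H]1CC[C@@]2(C)CC[C@@H]3O[C@]3(C)[C@@H]2[C@@H]1O
F3 | step 13 | 3β,4β-epoxyeudesman-6β-yl benzoate | CC(C)[C@@H]1CC[C@@]2(C)CC[C@@H]3O[C@]3(C)[C@@H]2[C@@H]1OC(=O)c1ccccc1
F4 | step 9 | 3α,4α-epoxyeudesman-6α-ol | CC(C)[C@@H]1CC[C@@]2(C)CC[C@H]3O[C@@]3(C)[C@@H]2[C@H]1O
F5 | step 9 | 3α,4α-epoxyeudesman-6-one | CC(C)[C@@H]1CC[C@@]2(C)CC[C@H]3O[C@@]3(C)[C@@H]2C1=O
F6 | step 9 | 3α,4α-epoxyeudesman-6β-ol | CC(C)[C@@H]1CC[C@@]2(C)CC[C@H]3O[C@@]3(C)[C@@H]2[C@@H]1O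
F7 | step 7 | 2,4,6-triisopropylbenzenesulfonylhydrazone of 13 | CC(C)[C@@H]1CC[C@@]2(C)CCCC(=NNS(=O)(=O)c3c(C(C)C)cc(C(C)C)cc3C(C)C)[C@@H]2[C@H]1O[Si](CC)(CC)CC
A1 | alternative 1 | 6β-(tert-butyldimethylsilyloxy)eudesma-1,4-dien-3-one | CC(C)[C@@H]1CC[C@@]2(C)C=CC(=O)C(C)=C2[C@@H]1O[Si](C)(C)C(C)(C)C
A2 | alternative 1 | 3-[(1R,2S)-1-(tert-butyldimethylsilyloxy)-4-iodo-2-isopropylbutyl]-2,4-dimethylphenol | CC(C)[C@H](CCI)[C@@H](O[Si](C)(C)C(C)(C)C)c1c(C)ccc(O)c1C
A3 | alternative 2 | 6β-(tert-butyldimethylsilyloxy)eudesm-3-ene-1β-carbaldehyde (trans-fused) | CC(C)[C@@H]1CC[C@@]2(C)[C@H](C=O)CC=C(C)[C@@H]2[C@@H]1O[Si](C)(C)C(C)(C)C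
A4 | alternative 2 | (2E,6S,7R,8E)-7-(tert-butyldimethylsilyloxy)-6-isopropyl-3,9-dimethylundeca-2,8,10-trienal | O=C/C=C(C)/CC[C@@H](C(C)C)[C@@H](O[Si](C)(C)C(C)(C)C)/C=C(C)/C=C
A5 | alternative 3 | eudesma-3,11-dien-6α-ol | CC(=C)[C@@H]1CC[C@@]2(C)CCC=C(C)[C@@H]2[C@H]1O
A6 | alternative 3 | 2,6-dimethyl-6-(4-methylpent-3-en-1-yl)cyclohex-2-ene-1-carbaldehyde, formyl group trans to the pentenyl chain | CC(C)=CCC[C@@]1(C)CCC=C(C)[C@@H]1C=O
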